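**Retrosynthetic overview**

1. The target is the O5 ester of the cis-(5S,6S)-5-hydroxy-6-[(E)-propenyl]-5,6-dihydro-2H-pyran-2-one ring (one ring, the δ-lactone) with (2E,4E,6S)-4,6-dimethyldodeca-2,4-dienoic acid.
2. Key disconnection: the C3–C4 single bond of the dienoate. The enabling feature is the side-chain diene C2=C3–C4(CH3)=C5H, in which C3 and the hydrogen on C5 are cis across C4=C5. This is the syn H/C adduct of a methyl-capped alkyne C4≡C5, and C1–C3 is an acrylate already carried on O5 of the lactone ring.
3. A ruthenium-hydride alkyne–acrylate hydrovinylation therefore joins the lactone acrylate and (S)-4-methyldec-2-yne in the last step, forming the bond and both E-alkenes with no by-product.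
4. Alkyne half: Evans methylation sets the side-chain stereocentre; Corey–Fuchs homologation with a methyl iodide quench gives the 2-alkyne.
5. Lactone half: Brown Z-alkoxyallylboration of crotonaldehyde sets C5/C6 (syn). The only ring, the lactone, is closed by ring-closing metathesis (step 10) before the key step; MOM removal and O5-acrylation follow.

Key step: step 13

Remark on the chemistry: the target is read as the (5S,6S)-cis lactone (the phomalactone core) acylated by the (2E,4E,6S) acid; crotonaldehyde is used as its E isomer.

**Alkyne half**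

Step 1
Reactants: 1 (S)-4-benzyloxazolidin-2-one; 2 octanoyl chloride
Product: 3 (S)-4-benzyl-3-octanoyloxazolidin-2-one
Conditions: Et3N, DMAP (cat.), CH2Cl2, 0 °C → rt
Reagents that add atoms: none
Why: N-Acylation of the oxazolidinone by the acid chloride under Et3N/DMAP (nucleophilic acyl substitution) is the standard loading of an Evans auxiliary and touches no stereocentre.

Step 2
Reactants: 3 (S)-4-benzyl-3-octanoyloxazolidin-2-one
Product: 5 (S)-4-benzyl-3-[(S)-2-methyloctanoyl]oxazolidin-2-one, via sodium Z-enolate 4 (not isolated)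
Conditions: NaN(SiMe3)2, THF, −78 °C; MeI, −78 → −30 °C
Reagents that add atoms: iodomethane, CI
Why: Evans asymmetric alkylation, in which the chelated sodium Z-enolate 4 is methylated on the face opposite the C4 benzyl group, should set the (S)-configured methyl-bearing carbon that becomes C6 of the side chain, the minor diastereomer being removable by chromatography.

Step 3
Reactants: 5 (S)-4-benzyl-3-[(S)-2-methyloctanoyl]oxazolidin-2-one
Product: 6 (S)-2-methyloctan-1-ol
Conditions: LiBH4, H2O (1 equiv), Et2O, 0 °C
Reagents that add atoms: none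
Why: Reductive cleavage of the imide by LiBH4 (hydride attack at the exocyclic carbonyl, activated by lithium chelation) should release the primary alcohol without epimerisation and return the auxiliary.

Step 4
Reactants: 6 (S)-2-methyloctan-1-ol
Product: 7 (S)-2-methyloctanal
Conditions: TEMPO (cat.), PhI(OAc)2, CH2Cl2, rt
Reagents that add atoms: none
Why: TEMPO-catalysed oxidation with PhI(OAc)2 stops at the aldehyde under non-basic conditions, so the α-stereocentre should survive if 7 is used at once.

Step 5
Reactants: 7 (S)-2-methyloctanal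
Product: 8 (S)-1,1-dibromo-3-methylnon-1-ene
Conditions: CBr4, PPh3, CH2Cl2, 0 °C
Reagents that add atoms: carbon tetrabromide, BrC(Br)(Br)Br
Why: First stage of the Corey–Fuchs alkyne synthesis, a Wittig-type dibromo-olefination by the ylide formed from PPh3 and CBr4, runs under neutral conditions that should leave the adjacent stereocentre intact.

Step 6
Reactants: 8 (S)-1,1-dibromo-3-methylnon-1-ene
Product: 10 (S)-4-methyldec-2-yne, via lithium acetylide 9 (not isolated)
Conditions: n-BuLi (2.1 equiv), THF, −78 °C; MeI, −78 °C → rt
Reagents that add atoms: iodomethane, CI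
Why: Second stage of the Corey–Fuchs sequence, in which n-BuLi converts the dibromoalkene by bromine–lithium exchange and Fritsch–Buttenberg–Wiechell rearrangement into lithium acetylide 9 that is C-methylated in the same flask, should give the 2-alkyne without touching the non-acidic propargylic stereocentre.

**Lactone half**

Step 7
Reactants: 11 prop-2-en-1-ol
Product: 12 3-(methoxymethoxy)prop-1-ene
Conditions: MOMCl, i-Pr2NEt, CH2Cl2, 0 °C → rt; distillation
Reagents that add atoms: chloromethyl methyl ether, COCCl
Why: O-Alkylation of the primary alcohol by the highly electrophilic α-chloro ether (MOM protection, a Williamson-type etherification) is routine and supplies the chelating group needed for the next step.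

Step 8
Reactants: 12 3-(methoxymethoxy)prop-1-ene; 13 (+)-B-methoxydiisopinocampheylborane, (+)-Ipc2BOMe, from (−)-α-pinene; 14 (E)-but-2-enal
Product: 17 (3S,4S,5E)-3-(methoxymethoxy)hepta-1,5-dien-4-ol, via Z-alkoxyallyllithium 15 (not isolated), via Z-alkoxyallyl-diisopinocampheylborane 16 (not isolated)
Conditions: s-BuLi, THF, −78 °C; 13; BF3·OEt2; 14, −78 °C; then NaOH, H2O2, 0 °C → rt
Reagents that add atoms: none
Why: Brown asymmetric alkoxyallylboration, in which kinetic deprotonation gives the chelated Z-alkoxyallyllithium 15, borylation gives 16, and 16 adds to the aldehyde through a closed chair (Zimmerman–Traxler) transition state, should translate the Z geometry into the syn C3/C4 relationship while the isopinocampheyl groups derived from (−)-α-pinene direct attack to the Re face of the aldehyde, setting both centres as S.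

Step 9
Reactants: 17 (3S,4S,5E)-3-(methoxymethoxy)hepta-1,5-dien-4-ol
Product: 18 (3S,4S,5E)-3-(methoxymethoxy)hepta-1,5-dien-4-yl prop-2-enoate
Conditions: acryloyl chloride, i-Pr2NEt, DMAP (cat.), CH2Cl2, −20 → 0 °C
Reagents that add atoms: acryloyl chloride, C=CC(=O)Cl
Why: Amine-mediated O-acylation of the secondary allylic alcohol by acryloyl chloride (nucleophilic acyl substitution) installs the second alkene for ring closure and affects no stereocentre.

Step 10
Reactants: 18 (3S,4S,5E)-3-(methoxymethoxy)hepta-1,5-dien-4-yl prop-2-enoate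
Product: 19 (5S,6S)-5-(methoxymethoxy)-6-[(E)-prop-1-enyl]-5,6-dihydro-2H-pyran-2-one
Conditions: first-generation Grubbs catalyst RuCl2(PCy3)2(=CHPh) (10 mol %), Ti(Oi-Pr)4 (30 mol %), CH2Cl2 (5 mM), reflux
Reagents that add atoms: none
Why: Ring-closing metathesis should start at the monosubstituted vinyl group and close onto the acrylate to give the six-membered α,β-unsaturated lactone (ring alkene necessarily Z), because the less reactive E-propenyl group could only close a five-membered ring, and Ti(Oi-Pr)4 breaks unproductive chelation of the carbene by the ester carbonyl.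

Step 11
Reactants: 19 (5S,6S)-5-(methoxymethoxy)-6-[(E)-prop-1-enyl]-5,6-dihydro-2H-pyran-2-one
Product: 21 (5S,6S)-5-hydroxy-6-[(E)-prop-1-enyl]-5,6-dihydro-2H-pyran-2-one, via bromomethyl ether 20 (not isolated)
Conditions: Me2BBr, CH2Cl2, −78 °C; then sat. aq. NaHCO3/THF
Reagents that add atoms: none
Why: Acetal cleavage by the Lewis acid Me2BBr at −78 °C (bromide attack at the O–CH2–O carbon to give bromomethyl ether 20, hydrolysed on bicarbonate work-up) is selective for MOM ethers and should leave the lactone, the allylic C6–O bond and both alkenes untouched.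

Step 12
Reactants: 21 (5S,6S)-5-hydroxy-6-[(E)-prop-1-enyl]-5,6-dihydro-2H-pyran-2-one
Product: 22 (5S,6S)-2-oxo-6-[(E)-prop-1-enyl]-5,6-dihydro-2H-pyran-5-yl prop-2-enoate
Conditions: acryloyl chloride, i-Pr2NEt, CH2Cl2, −40 → −10 °C
Reagents that add atoms: acryloyl chloride, C=CC(=O)Cl
Why: O-Acylation of the C5 hydroxyl by acryloyl chloride and a hindered amine at low temperature (nucleophilic acyl substitution, the analogue of the simple acetylation of this alcohol) should outrun base-induced β-elimination towards the 2-pyranone.

**Key coupling**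

Step 13
Reactants: 22 (5S,6S)-2-oxo-6-[(E)-prop-1-enyl]-5,6-dihydro-2H-pyran-5-yl prop-2-enoate; 10 (S)-4-methyldec-2-yne
Product: 23 (5S,6S)-2-oxo-6-[(E)-prop-1-enyl]-5,6-dihydro-2H-pyran-5-yl (2E,4E,6S)-4,6-dimethyldodeca-2,4-dienoate
Conditions: RuHCl(CO)(PPh3)3 (5–10 mol %), 10 (2 equiv), degassed DMF, 80 °C, Ar
Reagents that add atoms: none
Why: The divalent ruthenium hydride RuHCl(CO)(PPh3)3 adds H–Ru syn across the C2≡C3 triple bond of 10 with ruthenium on the methyl-bearing carbon, the alkenyl–ruthenium bond then inserts the terminal acrylate C=C of 22 (alkenyl to the β-carbon), and syn β-hydride elimination releases the dienoate and returns the hydride. The closest known reaction type is the ruthenium-hydride-catalysed hydrovinylation (linear co-dimerisation) of internal alkynes with acrylate esters, a redox-neutral relative of the Heck reaction, applied here to a more decorated acrylate. No ring is closed and no stereocentre is formed: C5 and C6 of the lactone and C6 of the side chain are carried through untouched, syn H/C delivery fixes the 4E geometry, and β-hydride elimination to the conjugated ester fixes 2E. Regioselectivity at the alkyne is needed and should come from the steric contrast between the methyl group and the α-branched alkyl group, which puts the bulky ruthenium centre and therefore the new C–C bond on the methyl side. Chemoselectivity among the three alkenes of 22 is needed and should come from the fact that only the acrylate is monosubstituted and electron-poor, whereas the ring enoate and the E-propenyl group are 1,2-disubstituted and insert far more slowly; an excess of 10 keeps the hydride occupied as alkenylruthenium and limits double-bond migration.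

**Compound list**

1 | (S)-4-benzyloxazolidin-2-one | O=C1OC[C@H](Cc2ccccc2)N1 | starting material
2 | octanoyl chloride | CCCCCCCC(=O)Cl | starting material
3 | (S)-4-benzyl-3-octanoyloxazolidin-2-one | CCCCCCCC(=O)N1[C@@H](Cc2ccccc2)COC1=O | intermediate
4 | sodium (Z)-1-[(S)-4-benzyl-2-oxooxazolidin-3-yl]oct-1-en-1-olate | CCCCCC/C=C(\[O-])N1[C@@H](Cc2ccccc2)COC1=O.[Na+] | intermediate
5 | (S)-4-benzyl-3-[(S)-2-methyloctanoyl]oxazolidin-2-one | CCCCCC[C@H](C)C(=O)N1[C@@H](Cc2ccccc2)COC1=O | intermediate
6 | (S)-2-methyloctan-1-ol | CCCCCC[C@H](C)CO | intermediate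
7 | (S)-2-methyloctanal | CCCCCC[C@H](C)C=O | intermediate
8 | (S)-1,1-dibromo-3-methylnon-1-ene | CCCCCC[C@H](C)C=C(Br)Br | intermediate
9 | lithium (S)-3-methylnon-1-yn-1-ide | CCCCCC[C@H](C)C#[C-].[Li+] | intermediate
10 | (S)-4-methyldec-2-yne | CCCCCC[C@H](C)C#CC | intermediate
11 | prop-2-en-1-ol | C=CCO | starting material
12 | 3-(methoxymethoxy)prop-1-ene | C=CCOCOC | intermediate
13 | (+)-B-methoxydiisopinocampheylborane | COB([C@H]1C[C@H]2C[C@@H]([C@@H]1C)C2(C)C)[C@H]1C[C@H]2C[C@@H]([C@@H]1C)C2(C)C | starting material
14 | (E)-but-2-enal | C/C=C/C=O | starting material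
15 | (Z)-3-(methoxymethoxy)allyllithium | [Li+].[CH2-]/C=C\OCOC | intermediate
16 | [(Z)-3-(methoxymethoxy)prop-2-en-1-yl]diisopinocampheylborane | COCO/C=C\CB([C@H]1C[C@H]2C[C@@H]([C@@H]1C)C2(C)C)[C@H]1C[C@H]2C[C@@H]([C@@H]1C)C2(C)C | intermediate
17 | (3S,4S,5E)-3-(methoxymethoxy)hepta-1,5-dien-4-ol | C/C=C/[C@H](O)[C@@H](OCOC)C=C | intermediate
18 | (3S,4S,5E)-3-(methoxymethoxy)hepta-1,5-dien-4-yl prop-2-enoate | C/C=C/[C@H](OC(=O)C=C)[C@@H](OCOC)C=C | intermediate
19 | (5S,6S)-5-(methoxymethoxy)-6-[(E)-prop-1-enyl]-5,6-dihydro-2H-pyran-2-one | C/C=C/[C@@H]1OC(=O)C=C[C@@H]1OCOC | intermediate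
20 | (5S,6S)-5-(bromomethoxy)-6-[(E)-prop-1-enyl]-5,6-dihydro-2H-pyran-2-one | C/C=C/[C@@H]1OC(=O)C=C[C@@H]1OCBr | intermediate
21 | (5S,6S)-5-hydroxy-6-[(E)-prop-1-enyl]-5,6-dihydro-2H-pyran-2-one (phomalactone) | C/C=C/[C@@H]1OC(=O)C=C[C@@H]1O | intermediate
22 | (5S,6S)-2-oxo-6-[(E)-prop-1-enyl]-5,6-dihydro-2H-pyran-5-yl prop-2-enoate | C/C=C/[C@@H]1OC(=O)C=C[C@@H]1OC(=O)C=C | intermediate
23 | (5S,6S)-2-oxo-6-[(E)-prop-1-enyl]-5,6-dihydro-2H-pyran-5-yl (2E,4E,6S)-4,6-dimethyldodeca-2,4-dienoate | C/C=C/[C@@H]1OC(=O)C=C[C@@H]1OC(=O)/C=C/C(C)=C/[C@@H](C)CCCCCC | target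

**Totals**

Total step count: 13.
Longest linear sequence: 7 steps (steps 1–6 then 13, or steps 7–12 then 13).

**Steps most likely to fail**

1. Step 13. The risk is loss of regiocontrol in the hydroruthenation, so that the C–C bond forms at C5 of the chain instead of C4, or hydride-induced double-bond migration in the lactone half during heating. The fallback replaces the catalytic hydrometalation by a stoichiometric one followed by a Heck reaction. It sets out from 10. Hydrozirconation with Cp2Zr(H)Cl (excess, THF, 50 °C, thermodynamic placement of zirconium on the methyl-bearing carbon) should give chlorobis(cyclopentadienyl)[(S,E)-4-methyldec-2-en-2-yl]zirconium F1. Iodination in the same flask (I2, 0 °C) should give (S,E)-2-iodo-4-methyldec-2-ene F2. Heck coupling of this iodide with acrylate 22 (Pd(OAc)2, PPh3, Ag2CO3, MeCN, 50 °C) should proceed with retention of the alkenyl geometry, and the fallback comes back to the route at 23.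

2. Step 10. The risk is that the ruthenium carbene engages the E-propenyl group, either by five-ring closure with loss of propene or by shortening the propenyl group through secondary metathesis with the ethene released. The fallback builds the lactone without metathesis and sets out from 17. Linear-selective hydroformylation of the terminal vinyl group (Rh(acac)(CO)2, Xantphos, CO/H2, toluene, 60 °C) should give, after spontaneous closure of the δ-hydroxy aldehyde, (5S,6S)-5-(methoxymethoxy)-6-[(E)-prop-1-enyl]oxan-2-ol F3. Oxidation of the lactol (TEMPO cat., PhI(OAc)2, CH2Cl2) should give (5S,6S)-5-(methoxymethoxy)-6-[(E)-prop-1-enyl]oxan-2-one F4. α-Selenenylation (LiN(SiMe3)2, PhSeBr, THF, −78 °C) should give (5S,6S)-5-(methoxymethoxy)-3-(phenylselanyl)-6-[(E)-prop-1-enyl]oxan-2-one F5. Oxidation and selenoxide syn-elimination (H2O2, pyridine, CH2Cl2, 0 °C) should then introduce the ring alkene, and the fallback comes back to the route at 19.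

3. Step 11. The risk is loss of the lactone during unmasking, by Lewis-acid ionisation of the allylic C6–O bond or by migration of the acyl group to the freed γ-hydroxyl to give the butenolide. The fallback removes the protecting group before any lactone exists and sets out from 17. Acidic methanolysis (HCl cat., MeOH, 40 °C) should give (3S,4S,5E)-hepta-1,5-diene-3,4-diol F6. Double acylation (acryloyl chloride, i-Pr2NEt, DMAP cat., CH2Cl2, 0 °C) should give (3S,4S,5E)-hepta-1,5-diene-3,4-diyl diprop-2-enoate F7. Ring-closing metathesis (first-generation Grubbs catalyst RuCl2(PCy3)2(=CHPh), Ti(Oi-Pr)4, CH2Cl2, reflux) from the terminal vinyl group can close the six-membered lactone with the C4 acrylate or only a strained butenolide with the C3 acrylate, so the C3 acrylate should remain as the O5 ester. The fallback comes back to the route at 22 and bypasses steps 9 to 12.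

**Further compounds**

F1 | step 13 | chlorobis(cyclopentadienyl)[(S,E)-4-methyldec-2-en-2-yl]zirconium | C/C(=C\[C@@H](C)CCCCCC)[Zr](Cl)(C1C=CC=C1)C1C=CC=C1
F2 | step 13 | (S,E)-2-iodo-4-methyldec-2-ene | I/C(C)=C/[C@@H](C)CCCCCC
F3 | step 10 | (5S,6S)-5-(methoxymethoxy)-6-[(E)-prop-1-enyl]oxan-2-ol (mixture at C2) | C/C=C/[C@@H]1OC(O)CC[C@@H]1OCOC
F4 | step 10 | (5S,6S)-5-(methoxymethoxy)-6-[(E)-prop-1-enyl]oxan-2-one | C/C=C/[C@@H]1OC(=O)CC[C@@H]1OCOC
F5 | step 10 | (5S,6S)-5-(methoxymethoxy)-3-(phenylselanyl)-6-[(E)-prop-1-enyl]oxan-2-one (mixture at C3) | C/C=C/[C@@H]1OC(=O)C([Se]c2ccccc2)C[C@@H]1OCOC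
F6 | step 11 | (3S,4S,5E)-hepta-1,5-diene-3,4-diol | C/C=C/[C@H](O)[C@@H](O)C=C
F7 | step 11 | (3S,4S,5E)-hepta-1,5-diene-3,4-diyl diprop-2-enoate | C/C=C/[C@H](OC(=O)C=C)[C@@H](OC(=O)C=C)C=C
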